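**Retrosynthetic overview**
1. The target is reached from a 19-membered macrolactam whose hydroquinone is carried as its dimethyl ether, by C7 carbamoylation, oxidative demethylation to the quinone, C15 desilylation and dithionite reduction.
2. Key disconnection: the anilide bond N1–C20 of the ansa ring (N1, C1–C16, C21, C20). C20 is an sp2 carbon of the benzene ring, ortho to the C21 oxygen and meta to C16, so it can be held as an aryl bromide and joined to the nitrogen of an acyclic primary (2E,4Z)-dienamide by copper-mediated amidation.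
3. The acyclic dienamide comes from Sonogashira coupling of a C5 terminal alkyne with (E)-3-iodo-2-methylacrylamide and cis-semireduction (4Z); the alkyne comes from a syn-propargylation of a C7 enal (C6, C7).
4. The enal comes from 3-bromo-2,5-dimethoxybenzaldehyde by two (Z)-crotylborations (C14/C15 and C10/C11), hydroformylation (C11), enamine-catalysed α-benzoyloxylation (C12) and a Wittig reaction (C8=C9).
5. Ring order: the benzene ring is bought; the macrolactam is the only ring formed (step 19).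

Key step: step 19

Remark on the chemistry: positions follow the ansamycin numbering (C1 amide carbonyl to C15 benzylic carbon; ring carbons C16–C21 with N on C20 and O on C18 and C21); the hydroquinone is assumed to be air-sensitive and is therefore released only in the last step under argon.

**Route**

Step 1
Reactants: 1 2-hydroxy-5-methoxybenzaldehyde
Product: 2 3-bromo-2-hydroxy-5-methoxybenzaldehyde
Conditions: Br2, NaOAc, AcOH, rt
Reagents that add atoms: bromine, BrBr
Why: Electrophilic aromatic bromination, in which the free phenol directs to its only open ortho position (the future C20) because its para position carries the methoxy group.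

Step 2
Reactants: 2 3-bromo-2-hydroxy-5-methoxybenzaldehyde
Product: 3 3-bromo-2,5-dimethoxybenzaldehyde
Conditions: MeI, K2CO3, DMF, rt
Reagents that add atoms: iodomethane, CI
Why: Williamson ether synthesis (SN2 methylation of the phenoxide), which masks the future hydroquinone as a para-dimethoxyarene.

Step 3
Reactants: 3 3-bromo-2,5-dimethoxybenzaldehyde
Product: 4 (1R,2S)-1-(3-bromo-2,5-dimethoxyphenyl)-2-methylbut-3-en-1-ol
Conditions: (Z)-but-2-ene, n-BuLi, KOt-Bu, THF, −78 to −45 °C; (+)-Ipc2BOMe, −78 °C; BF3·OEt2; then 3, −78 °C; NaOH, H2O2, rt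
Reagents that add atoms: (Z)-but-2-ene, C/C=C\C, transferred as (Z)-but-2-enyl-diisopinocampheylborane, C/C=C\CB([C@H]1C[C@H]2C[C@@H]([C@@H]1C)C2(C)C)[C@H]1C[C@H]2C[C@@H]([C@@H]1C)C2(C)C
Why: Brown (Z)-crotylboration, in which the chair-like six-membered transition state converts the (Z)-geometry into the syn C14-methyl/C15-hydroxyl pair and the isopinocampheyl groups derived from (−)-α-pinene select the aldehyde face that should give 15R,14S.

Step 4
Reactants: 4 (1R,2S)-1-(3-bromo-2,5-dimethoxyphenyl)-2-methylbut-3-en-1-ol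
Product: 5 {[(1R,2S)-1-(3-bromo-2,5-dimethoxyphenyl)-2-methylbut-3-en-1-yl]oxy}(tert-butyl)dimethylsilane
Conditions: TBSOTf, 2,6-lutidine, CH2Cl2, −78 to 0 °C
Reagents that add atoms: tert-butyldimethylsilyl trifluoromethanesulfonate, CC(C)(C)[Si](C)(C)OS(=O)(=O)C(F)(F)F
Why: Silyl ether formation at the hindered benzylic hydroxyl with a silyl triflate and a non-nucleophilic base, which touches no stereocentre.

Step 5
Reactants: 5 {[(1R,2S)-1-(3-bromo-2,5-dimethoxyphenyl)-2-methylbut-3-en-1-yl]oxy}(tert-butyl)dimethylsilane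
Product: 6 (4S,5R)-5-(3-bromo-2,5-dimethoxyphenyl)-5-[(tert-butyldimethylsilyl)oxy]-4-methylpentanal
Conditions: CO/H2 (1:1, 10 bar), Rh(acac)(CO)2 (1 mol %), Xantphos (2 mol %), toluene, 80 °C
Reagents that add atoms: carbon monoxide, [C-]#[O+]
Why: Linear-selective rhodium-catalysed hydroformylation, in which the wide-bite-angle diphosphine and the allylic branching place the formyl carbon (C11) on the terminal alkene carbon while the aryl bromide and C14/C15 stay untouched.

Step 6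
Reactants: 6 (4S,5R)-5-(3-bromo-2,5-dimethoxyphenyl)-5-[(tert-butyldimethylsilyl)oxy]-4-methylpentanal
Product: 7 (2S,4S,5R)-5-(3-bromo-2,5-dimethoxyphenyl)-5-[(tert-butyldimethylsilyl)oxy]-4-methyl-1-oxopentan-2-yl benzoate
Conditions: dibenzoyl peroxide, (S)-2-(triphenylmethyl)pyrrolidine (10 mol %), hydroquinone (10 mol %), THF, 0 °C
Reagents that add atoms: dibenzoyl peroxide, O=C(OOC(=O)c1ccccc1)c1ccccc1
Why: Enamine-catalysed asymmetric α-benzoyloxylation of an aldehyde, in which the trityl group of the (S)-catalyst shields one face of the (E)-enamine so that the peroxide is attacked from the open face and C12 should be set as S under catalyst control.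

Step 7
Reactants: 7 (2S,4S,5R)-5-(3-bromo-2,5-dimethoxyphenyl)-5-[(tert-butyldimethylsilyl)oxy]-4-methyl-1-oxopentan-2-yl benzoate
Product: 9 (3S,4R,5S,7S,8R)-8-(3-bromo-2,5-dimethoxyphenyl)-8-[(tert-butyldimethylsilyl)oxy]-3,7-dimethyloct-1-ene-4,5-diol, via C12 monobenzoate 8 (not isolated)
Conditions: (Z)-but-2-ene, n-BuLi, KOt-Bu, THF, −78 to −45 °C; (+)-Ipc2BOMe; BF3·OEt2; then crude 7, −78 °C; NaOH, H2O2, MeOH/H2O, 0 °C to rt
Reagents that add atoms: (Z)-but-2-ene, C/C=C\C, transferred as (Z)-but-2-enyl-diisopinocampheylborane, C/C=C\CB([C@H]1C[C@H]2C[C@@H]([C@@H]1C)C2(C)C)[C@H]1C[C@H]2C[C@@H]([C@@H]1C)C2(C)C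
Why: Brown (Z)-crotylboration under reagent control, in which the chair transition state gives the syn C10-methyl/C11-hydroxyl pair and the reagent selects the face that puts the C11 hydroxyl anti to the C12 benzoate (also the Cornforth-preferred sense for a (Z)-crotylborane and an α-oxygenated aldehyde, so the pairing should be matched), after which the alkaline peroxide work-up cleaves the borinate and saponifies the benzoate.

Step 8
Reactants: 9 (3S,4R,5S,7S,8R)-8-(3-bromo-2,5-dimethoxyphenyl)-8-[(tert-butyldimethylsilyl)oxy]-3,7-dimethyloct-1-ene-4,5-diol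
Product: 10 {[(1R,2S,4S,5R,6S)-1-(3-bromo-2,5-dimethoxyphenyl)-4,5-dimethoxy-2,6-dimethyloct-7-en-1-yl]oxy}(tert-butyl)dimethylsilane
Conditions: NaH, MeI, THF/DMF, 0 °C to rt
Reagents that add atoms: iodomethane, CI
Why: Double Williamson methylation of the C11 and C12 alkoxides, which cannot epimerise either carbinol because the C–O bonds are not broken and no acidic C–H is adjacent.

Step 9
Reactants: 10 {[(1R,2S,4S,5R,6S)-1-(3-bromo-2,5-dimethoxyphenyl)-4,5-dimethoxy-2,6-dimethyloct-7-en-1-yl]oxy}(tert-butyl)dimethylsilane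
Product: 11 (2R,3R,4S,6S,7R)-7-(3-bromo-2,5-dimethoxyphenyl)-7-[(tert-butyldimethylsilyl)oxy]-3,4-dimethoxy-2,6-dimethylheptanal
Conditions: OsO4 (2 mol %), NaIO4, 2,6-lutidine, dioxane/H2O (3:1), rt
Reagents that add atoms: osmium tetroxide, O=[Os](=O)(=O)=O; sodium periodate, [Na+].[O-]I(=O)(=O)=O
Why: Johnson–Lemieux oxidative cleavage of the only alkene to the C9 aldehyde, with 2,6-lutidine buffering the medium so that C10 is not epimerised and methanol is not eliminated.

Step 10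
Reactants: 11 (2R,3R,4S,6S,7R)-7-(3-bromo-2,5-dimethoxyphenyl)-7-[(tert-butyldimethylsilyl)oxy]-3,4-dimethoxy-2,6-dimethylheptanal
Product: 12 (2E,4S,5R,6S,8S,9R)-9-(3-bromo-2,5-dimethoxyphenyl)-9-[(tert-butyldimethylsilyl)oxy]-5,6-dimethoxy-2,4,8-trimethylnon-2-enal
Conditions: Ph3P=C(Me)CHO, toluene, 90 °C
Reagents that add atoms: 2-(triphenylphosphoranylidene)propanal, CC(C=O)=P(c1ccccc1)(c1ccccc1)c1ccccc1
Why: Wittig olefination with a stabilised ylide, which should give the (E)-trisubstituted C8=C9 enal and needs no external base that could epimerise C10.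

Step 11
Reactants: 13 but-3-yn-2-ol (single enantiomer, the one that leads to 16 in step 13)
Product: 14 but-3-yn-2-yl methanesulfonate
Conditions: MsCl, Et3N, CH2Cl2, −78 °C
Reagents that add atoms: methanesulfonyl chloride, CS(Cl)(=O)=O
Why: O-Sulfonylation of the alcohol, which leaves the C–O stereocentre intact.

Step 12
Reactants: 14 but-3-yn-2-yl methanesulfonate
Product: 15 buta-1,2-dien-1-yl(tributyl)stannane
Conditions: Bu3SnH, LiN(i-Pr)2, THF, −78 °C; CuBr·SMe2; then 14, −78 °C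
Reagents that add atoms: tributyltin hydride, CCCC[SnH](CCCC)CCCC
Why: Anti SN2′ displacement of the propargylic mesylate by the stannylcuprate, which transfers the central chirality of 14 to the allene axis.

Step 13
Reactants: 12 (2E,4S,5R,6S,8S,9R)-9-(3-bromo-2,5-dimethoxyphenyl)-9-[(tert-butyldimethylsilyl)oxy]-5,6-dimethoxy-2,4,8-trimethylnon-2-enal and 15 buta-1,2-dien-1-yl(tributyl)stannane (enantiomer that gives the drawn configuration of 16)
Product: 16 (3S,4R,5E,7S,8R,9S,11S,12R)-12-(3-bromo-2,5-dimethoxyphenyl)-12-[(tert-butyldimethylsilyl)oxy]-8,9-dimethoxy-3,5,7,11-tetramethyldodec-5-en-1-yn-4-ol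
Conditions: BF3·OEt2, CH2Cl2, −78 °C
Reagents that add atoms: none
Why: Marshall propargylation, in which the BF3-activated enal and the allenylstannane react through an open antiperiplanar transition state with anti SE2′ delivery, so that the allene axis of the chosen enantiomer should fix C6 as S and the syn C6/C7 relationship (7R) under reagent control.

Step 14
Reactants: 17 diethyl 2-methylpropanedioate
Product: 18 diethyl 2-(diiodomethyl)-2-methylpropanedioate
Conditions: NaH, Et2O, 0 °C; CHI3, reflux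
Reagents that add atoms: iodoform, IC(I)I
Why: C-Alkylation of the malonate enolate with iodoform by displacement of iodide.

Step 15
Reactants: 18 diethyl 2-(diiodomethyl)-2-methylpropanedioate
Product: 20 (2E)-3-iodo-2-methylprop-2-enoic acid, via dipotassium dicarboxylate 19 (not isolated)
Conditions: KOH, EtOH/H2O, reflux; then aq. HCl
Reagents that add atoms: potassium hydroxide, [K+].[OH-]
Why: Saponification followed by decarboxylative (Grob-type) elimination of iodide, which converges on the (E)-iodoalkene with iodine trans to the carboxyl group.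

Step 16
Reactants: 20 (2E)-3-iodo-2-methylprop-2-enoic acid
Product: 22 (2E)-3-iodo-2-methylprop-2-enamide, via acid chloride 21 (not isolated)
Conditions: (COCl)2, DMF (cat.), CH2Cl2, 0 °C to rt; then NH3 (0.5 M in dioxane), 0 °C
Reagents that add atoms: ammonia, N
Why: Acyl chloride formation and aminolysis (nucleophilic acyl substitution), which leave the alkene geometry unchanged.

Step 17
Reactants: 16 (3S,4R,5E,7S,8R,9S,11S,12R)-12-(3-bromo-2,5-dimethoxyphenyl)-12-[(tert-butyldimethylsilyl)oxy]-8,9-dimethoxy-3,5,7,11-tetramethyldodec-5-en-1-yn-4-ol and 22 (2E)-3-iodo-2-methylprop-2-enamide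
Product: 23 (2E,6S,7R,8E,10S,11R,12S,14S,15R)-15-(3-bromo-2,5-dimethoxyphenyl)-15-[(tert-butyldimethylsilyl)oxy]-7-hydroxy-11,12-dimethoxy-2,6,8,10,14-pentamethylpentadeca-2,8-dien-4-ynamide
Conditions: Pd(PPh3)2Cl2 (5 mol %), CuI (10 mol %), Et3N, THF, rt
Reagents that add atoms: none
Why: Sonogashira coupling, in which zerovalent palladium inserts into the vinyl C–I bond far faster than into the hindered electron-rich aryl C–Br bond and the (E)-geometry of the iodoalkene is retained.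

Step 18
Reactants: 23 (2E,6S,7R,8E,10S,11R,12S,14S,15R)-15-(3-bromo-2,5-dimethoxyphenyl)-15-[(tert-butyldimethylsilyl)oxy]-7-hydroxy-11,12-dimethoxy-2,6,8,10,14-pentamethylpentadeca-2,8-dien-4-ynamide
Product: 24 (2E,4Z,6S,7R,8E,10S,11R,12S,14S,15R)-15-(3-bromo-2,5-dimethoxyphenyl)-15-[(tert-butyldimethylsilyl)oxy]-7-hydroxy-11,12-dimethoxy-2,6,8,10,14-pentamethylpentadeca-2,4,8-trienamide
Conditions: Zn dust activated with Cu(OAc)2 and AgNO3, MeOH/H2O (1:1), rt
Reagents that add atoms: none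
Why: Boland reduction, in which activated zinc adds two hydrogens cis across the conjugated alkyne only, which should give the (4Z)-alkene without reducing the aryl bromide or the other alkenes.

Step 19
Reactants: 24 (2E,4Z,6S,7R,8E,10S,11R,12S,14S,15R)-15-(3-bromo-2,5-dimethoxyphenyl)-15-[(tert-butyldimethylsilyl)oxy]-7-hydroxy-11,12-dimethoxy-2,6,8,10,14-pentamethylpentadeca-2,4,8-trienamide
Product: 25 (4E,6Z,8S,9R,10E,12S,13R,14S,16S,17R)-17-[(tert-butyldimethylsilyl)oxy]-9-hydroxy-13,14,20,22-tetramethoxy-4,8,10,12,16-pentamethyl-2-azabicyclo[16.3.1]docosa-1(22),4,6,10,18,20-hexaen-3-one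
Conditions: CuI (50 mol %), N,N′-dimethylethylenediamine (1 equiv), K2CO3 (3 equiv), degassed toluene (2 mM), 100 °C, argon
Reagents that add atoms: none
Why: The deprotonated primary amide binds diamine-ligated monovalent copper, the copper amidate activates the C20–Br bond (oxidative addition to a trivalent copper aryl amidate) and reductive elimination forges N1–C20. The closest known reaction type is the copper/diamine-catalysed Goldberg N-arylation of primary amides by aryl bromides, which is established for macrocyclic closures onto ortho-alkoxy bromoarenes. The 19-membered ansa ring (N1, C1–C16, C21, C20) is closed end-to-end as a meta-bridged macrolactam by intramolecular aryl amidation under high dilution, with the (2E,4Z)-diene and the (8E)-alkene stiffening the tether. No stereocentre is formed, and the seven existing ones carry no hydrogen that K2CO3 can remove. The step needs N- over O-arylation, ring closure over oligomerisation and retention of the (4Z) geometry; the far more acidic amide N–H under diamine ligation secures the first against the free C7 hydroxyl, the 2 mM concentration the second, and the absence of hydride or radical intermediates the third, while the small ortho C21 methoxy group does not block the copper centre.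

Step 20
Reactants: 25 (4E,6Z,8S,9R,10E,12S,13R,14S,16S,17R)-17-[(tert-butyldimethylsilyl)oxy]-9-hydroxy-13,14,20,22-tetramethoxy-4,8,10,12,16-pentamethyl-2-azabicyclo[16.3.1]docosa-1(22),4,6,10,18,20-hexaen-3-one
Product: 27 [(4E,6Z,8S,9R,10E,12S,13R,14S,16S,17R)-17-[(tert-butyldimethylsilyl)oxy]-13,14,20,22-tetramethoxy-4,8,10,12,16-pentamethyl-3-oxo-2-azabicyclo[16.3.1]docosa-1(22),4,6,10,18,20-hexaen-9-yl] carbamate, via N-trichloroacetyl carbamate 26 (not isolated)
Conditions: Cl3CC(O)NCO, CH2Cl2, 0 °C; then K2CO3, MeOH, rt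
Reagents that add atoms: trichloroacetyl isocyanate, O=C=NC(=O)C(Cl)(Cl)Cl
Why: Carbamoylation of the only free hydroxyl (C7) by the electrophilic isocyanate followed by mild methanolysis of the N-trichloroacetyl group, with retention at C7 because the C–O bond is not broken.

Step 21
Reactants: 27 [(4E,6Z,8S,9R,10E,12S,13R,14S,16S,17R)-17-[(tert-butyldimethylsilyl)oxy]-13,14,20,22-tetramethoxy-4,8,10,12,16-pentamethyl-3-oxo-2-azabicyclo[16.3.1]docosa-1(22),4,6,10,18,20-hexaen-9-yl] carbamate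
Product: 28 [(4E,6Z,8S,9R,10E,12S,13R,14S,16S,17R)-17-[(tert-butyldimethylsilyl)oxy]-13,14-dimethoxy-4,8,10,12,16-pentamethyl-3,20,22-trioxo-2-azabicyclo[16.3.1]docosa-1(21),4,6,10,18-pentaen-9-yl] carbamate
Conditions: (NH4)2Ce(NO3)6, MeCN/H2O (4:1), −10 to 0 °C
Reagents that add atoms: water, O
Why: Oxidative demethylation of the para-dimethoxy anilide by two one-electron oxidations with tetravalent cerium and attack of water at the two ipso carbons, which should give the para-quinone because the two methoxy groups are para to each other.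

Step 22
Reactants: 28 [(4E,6Z,8S,9R,10E,12S,13R,14S,16S,17R)-17-[(tert-butyldimethylsilyl)oxy]-13,14-dimethoxy-4,8,10,12,16-pentamethyl-3,20,22-trioxo-2-azabicyclo[16.3.1]docosa-1(21),4,6,10,18-pentaen-9-yl] carbamate
Product: 29 [(4E,6Z,8S,9R,10E,12S,13R,14S,16S,17R)-17-hydroxy-13,14-dimethoxy-4,8,10,12,16-pentamethyl-3,20,22-trioxo-2-azabicyclo[16.3.1]docosa-1(21),4,6,10,18-pentaen-9-yl] carbamate
Conditions: HF·pyridine, pyridine, THF, 0 °C to rt
Reagents that add atoms: none
Why: Fluoride-mediated cleavage of the Si–O bond under buffered conditions that the quinone, carbamate and diene tolerate, with C15 unchanged because its C–O bond is not broken.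

Step 23
Reactants: 29 [(4E,6Z,8S,9R,10E,12S,13R,14S,16S,17R)-17-hydroxy-13,14-dimethoxy-4,8,10,12,16-pentamethyl-3,20,22-trioxo-2-azabicyclo[16.3.1]docosa-1(21),4,6,10,18-pentaen-9-yl] carbamate
Product: 30 [(4E,6Z,8S,9R,10E,12S,13R,14S,16S,17R)-17,20,22-trihydroxy-13,14-dimethoxy-4,8,10,12,16-pentamethyl-3-oxo-2-azabicyclo[16.3.1]docosa-1(22),4,6,10,18,20-hexaen-9-yl] carbamate (CNP0532580.1)
Conditions: Na2S2O4, EtOAc/H2O, rt, argon
Reagents that add atoms: none
Why: Two-electron reduction of the quinone to the hydroquinone by dithionite in a two-phase system, which affects no other functional group.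

**Compound list**

1 | 2-hydroxy-5-methoxybenzaldehyde | COc1ccc(O)c(C=O)c1 | starting material
2 | 3-bromo-2-hydroxy-5-methoxybenzaldehyde | COc1cc(Br)c(O)c(C=O)c1 | intermediate
3 | 3-bromo-2,5-dimethoxybenzaldehyde | COc1cc(Br)c(OC)c(C=O)c1 | intermediate
4 | (1R,2S)-1-(3-bromo-2,5-dimethoxyphenyl)-2-methylbut-3-en-1-ol | COc1cc(Br)c(OC)c(c1)[C@H](O)[C@@H](C)C=C | intermediate
5 | {[(1R,2S)-1-(3-bromo-2,5-dimethoxyphenyl)-2-methylbut-3-en-1-yl]oxy}(tert-butyl)dimethylsilane | COc1cc(Br)c(OC)c(c1)[C@H](O[Si](C)(C)C(C)(C)C)[C@@H](C)C=C | intermediate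
6 | (4S,5R)-5-(3-bromo-2,5-dimethoxyphenyl)-5-[(tert-butyldimethylsilyl)oxy]-4-methylpentanal | COc1cc(Br)c(OC)c(c1)[C@H](O[Si](C)(C)C(C)(C)C)[C@@H](C)CCC=O | intermediate
7 | (2S,4S,5R)-5-(3-bromo-2,5-dimethoxyphenyl)-5-[(tert-butyldimethylsilyl)oxy]-4-methyl-1-oxopentan-2-yl benzoate | COc1cc(Br)c(OC)c(c1)[C@H](O[Si](C)(C)C(C)(C)C)[C@@H](C)C[C@H](OC(=O)c1ccccc1)C=O | intermediate
8 | (3S,4R,5S,7S,8R)-8-(3-bromo-2,5-dimethoxyphenyl)-8-[(tert-butyldimethylsilyl)oxy]-4-hydroxy-3,7-dimethyloct-1-en-5-yl benzoate | COc1cc(Br)c(OC)c(c1)[C@H](O[Si](C)(C)C(C)(C)C)[C@@H](C)C[C@H](OC(=O)c1ccccc1)[C@H](O)[C@@H](C)C=C | intermediate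
9 | (3S,4R,5S,7S,8R)-8-(3-bromo-2,5-dimethoxyphenyl)-8-[(tert-butyldimethylsilyl)oxy]-3,7-dimethyloct-1-ene-4,5-diol | COc1cc(Br)c(OC)c(c1)[C@H](O[Si](C)(C)C(C)(C)C)[C@@H](C)C[C@H](O)[C@H](O)[C@@H](C)C=C | intermediate
10 | {[(1R,2S,4S,5R,6S)-1-(3-bromo-2,5-dimethoxyphenyl)-4,5-dimethoxy-2,6-dimethyloct-7-en-1-yl]oxy}(tert-butyl)dimethylsilane | COc1cc(Br)c(OC)c(c1)[C@H](O[Si](C)(C)C(C)(C)C)[C@@H](C)C[C@H](OC)[C@H](OC)[C@@H](C)C=C | intermediate
11 | (2R,3R,4S,6S,7R)-7-(3-bromo-2,5-dimethoxyphenyl)-7-[(tert-butyldimethylsilyl)oxy]-3,4-dimethoxy-2,6-dimethylheptanal | COc1cc(Br)c(OC)c(c1)[C@H](O[Si](C)(C)C(C)(C)C)[C@@H](C)C[C@H](OC)[C@H](OC)[C@@H](C)C=O | intermediate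
12 | (2E,4S,5R,6S,8S,9R)-9-(3-bromo-2,5-dimethoxyphenyl)-9-[(tert-butyldimethylsilyl)oxy]-5,6-dimethoxy-2,4,8-trimethylnon-2-enal | COc1cc(Br)c(OC)c(c1)[C@H](O[Si](C)(C)C(C)(C)C)[C@@H](C)C[C@H](OC)[C@H](OC)[C@@H](C)/C=C(\C)C=O | intermediate
13 | but-3-yn-2-ol (one enantiomer; hand of 13–15 not drawn) | CC(O)C#C | starting material
14 | but-3-yn-2-yl methanesulfonate | CC(OS(C)(=O)=O)C#C | intermediate
15 | buta-1,2-dien-1-yl(tributyl)stannane | [H]C(C)=C=C([H])[Sn](CCCC)(CCCC)CCCC | intermediate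
16 | (3S,4R,5E,7S,8R,9S,11S,12R)-12-(3-bromo-2,5-dimethoxyphenyl)-12-[(tert-butyldimethylsilyl)oxy]-8,9-dimethoxy-3,5,7,11-tetramethyldodec-5-en-1-yn-4-ol | COc1cc(Br)c(OC)c(c1)[C@H](O[Si](C)(C)C(C)(C)C)[C@@H](C)C[C@H](OC)[C@H](OC)[C@@H](C)/C=C(\C)[C@H](O)[C@@H](C)C#C | intermediate
17 | diethyl 2-methylpropanedioate | CCOC(=O)C(C)C(=O)OCC | starting material
18 | diethyl 2-(diiodomethyl)-2-methylpropanedioate | CCOC(=O)C(C)(C(I)I)C(=O)OCC | intermediate
19 | dipotassium 2-(diiodomethyl)-2-methylpropanedioate | [K+].[K+].[O-]C(=O)C(C)(C(I)I)C([O-])=O | intermediate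
20 | (2E)-3-iodo-2-methylprop-2-enoic acid | OC(=O)/C(C)=C/I | intermediate
21 | (2E)-3-iodo-2-methylprop-2-enoyl chloride | ClC(=O)/C(C)=C/I | intermediate
22 | (2E)-3-iodo-2-methylprop-2-enamide | NC(=O)/C(C)=C/I | intermediate
23 | (2E,6S,7R,8E,10S,11R,12S,14S,15R)-15-(3-bromo-2,5-dimethoxyphenyl)-15-[(tert-butyldimethylsilyl)oxy]-7-hydroxy-11,12-dimethoxy-2,6,8,10,14-pentamethylpentadeca-2,8-dien-4-ynamide | COc1cc(Br)c(OC)c(c1)[C@H](O[Si](C)(C)C(C)(C)C)[C@@H](C)C[C@H](OC)[C@H](OC)[C@@H](C)/C=C(\C)[C@H](O)[C@@H](C)C#C/C=C(\C)C(N)=O | intermediate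
24 | (2E,4Z,6S,7R,8E,10S,11R,12S,14S,15R)-15-(3-bromo-2,5-dimethoxyphenyl)-15-[(tert-butyldimethylsilyl)oxy]-7-hydroxy-11,12-dimethoxy-2,6,8,10,14-pentamethylpentadeca-2,4,8-trienamide | COc1cc(Br)c(OC)c(c1)[C@H](O[Si](C)(C)C(C)(C)C)[C@@H](C)C[C@H](OC)[C@H](OC)[C@@H](C)/C=C(\C)[C@H](O)[C@@H](C)\C=C/C=C(\C)C(N)=O | intermediate
25 | (4E,6Z,8S,9R,10E,12S,13R,14S,16S,17R)-17-[(tert-butyldimethylsilyl)oxy]-9-hydroxy-13,14,20,22-tetramethoxy-4,8,10,12,16-pentamethyl-2-azabicyclo[16.3.1]docosa-1(22),4,6,10,18,20-hexaen-3-one | CO[C@H]1[C@@H](OC)C[C@H](C)[C@@H](O[Si](C)(C)C(C)(C)C)c2cc(OC)cc(c2OC)NC(=O)/C(C)=C/C=C\[C@H](C)[C@@H](O)/C(C)=C/[C@@H]1C | intermediate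
26 | N-trichloroacetyl carbamate of 25 at the C7 oxygen | CO[C@H]1[C@@H](OC)C[C@H](C)[C@@H](O[Si](C)(C)C(C)(C)C)c2cc(OC)cc(c2OC)NC(=O)/C(C)=C/C=C\[C@H](C)[C@@H](OC(=O)NC(=O)C(Cl)(Cl)Cl)/C(C)=C/[C@@H]1C | intermediate
27 | [(4E,6Z,8S,9R,10E,12S,13R,14S,16S,17R)-17-[(tert-butyldimethylsilyl)oxy]-13,14,20,22-tetramethoxy-4,8,10,12,16-pentamethyl-3-oxo-2-azabicyclo[16.3.1]docosa-1(22),4,6,10,18,20-hexaen-9-yl] carbamate | CO[C@H]1[C@@H](OC)C[C@H](C)[C@@H](O[Si](C)(C)C(C)(C)C)c2cc(OC)cc(c2OC)NC(=O)/C(C)=C/C=C\[C@H](C)[C@@H](OC(N)=O)/C(C)=C/[C@@H]1C | intermediate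
28 | [(4E,6Z,8S,9R,10E,12S,13R,14S,16S,17R)-17-[(tert-butyldimethylsilyl)oxy]-13,14-dimethoxy-4,8,10,12,16-pentamethyl-3,20,22-trioxo-2-azabicyclo[16.3.1]docosa-1(21),4,6,10,18-pentaen-9-yl] carbamate | CO[C@H]1[C@@H](OC)C[C@H](C)[C@@H](O[Si](C)(C)C(C)(C)C)C2=CC(=O)C=C(C2=O)NC(=O)/C(C)=C/C=C\[C@H](C)[C@@H](OC(N)=O)/C(C)=C/[C@@H]1C | intermediate
29 | [(4E,6Z,8S,9R,10E,12S,13R,14S,16S,17R)-17-hydroxy-13,14-dimethoxy-4,8,10,12,16-pentamethyl-3,20,22-trioxo-2-azabicyclo[16.3.1]docosa-1(21),4,6,10,18-pentaen-9-yl] carbamate | CO[C@H]1[C@@H](OC)C[C@H](C)[C@@H](O)C2=CC(=O)C=C(C2=O)NC(=O)/C(C)=C/C=C\[C@H](C)[C@@H](OC(N)=O)/C(C)=C/[C@@H]1C | intermediate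
30 | [(4E,6Z,8S,9R,10E,12S,13R,14S,16S,17R)-17,20,22-trihydroxy-13,14-dimethoxy-4,8,10,12,16-pentamethyl-3-oxo-2-azabicyclo[16.3.1]docosa-1(22),4,6,10,18,20-hexaen-9-yl] carbamate | CO[C@H]1[C@@H](OC)C[C@H](C)[C@@H](O)c2cc(O)cc(c2O)NC(=O)/C(C)=C/C=C\[C@H](C)[C@@H](OC(N)=O)/C(C)=C/[C@@H]1C | target

**Step count**

Total: 23 steps. Longest linear sequence: 18 steps (steps 1–10, 13, 17–23) from 2-hydroxy-5-methoxybenzaldehyde.

**Steps most likely to fail**

Step 19 (macrocyclic amidation). Intermolecular amidation to oligomers, arylation or conjugate addition by the free C7 hydroxyl, or thermal isomerisation of the (4Z)-alkene during long heating may compete with ring closure. The fallback reverses the polarity of the arene and closes the same N1–C20 bond oxidatively near room temperature. Setting out from 24, Miyaura borylation (B2pin2, Pd(dppf)Cl2, KOAc, dioxane, 80 °C) should give the aryl pinacol boronate (2E,4Z,6S,7R,8E,10S,11R,12S,14S,15R)-15-[(tert-butyldimethylsilyl)oxy]-15-[2,5-dimethoxy-3-(4,4,5,5-tetramethyl-1,3,2-dioxaborolan-2-yl)phenyl]-7-hydroxy-11,12-dimethoxy-2,6,8,10,14-pentamethylpentadeca-2,4,8-trienamide F1. An intramolecular Chan–Lam amidation (Cu(OAc)2, Et3N, 4 Å molecular sieves, MeCN, O2, rt to 40 °C, 2 mM) should then return to the route at 25.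

Step 13 (syn-propargylation). The open transition state may discriminate poorly between syn and anti approach on an enal whose α-carbon is sp2, and the allenylstannane may lose enantiomeric purity before it reacts. The fallback sets C6 and C7 by an auxiliary-controlled aldol instead. Setting out from 12, a chelation-controlled titanium syn-aldol with (4S)-4-benzyl-3-propanoyl-1,3-thiazolidine-2-thione (TiCl4, i-Pr2NEt, CH2Cl2, −78 °C) should give (2R,3R,4E,6S,7R,8S,10S,11R)-1-[(4S)-4-benzyl-2-thioxo-1,3-thiazolidin-3-yl]-11-(3-bromo-2,5-dimethoxyphenyl)-11-[(tert-butyldimethylsilyl)oxy]-3-hydroxy-7,8-dimethoxy-2,4,6,10-tetramethylundec-4-en-1-one F2. Silylation (TESOTf, 2,6-lutidine) should give its C7 triethylsilyl ether F3. Reduction with i-Bu2AlH (CH2Cl2, −78 °C) should release the auxiliary and give (2R,3R,4E,6S,7R,8S,10S,11R)-11-(3-bromo-2,5-dimethoxyphenyl)-11-[(tert-butyldimethylsilyl)oxy]-7,8-dimethoxy-2,4,6,10-tetramethyl-3-[(triethylsilyl)oxy]undec-4-enal F4. Homologation with the Ohira–Bestmann reagent (dimethyl (1-diazo-2-oxopropyl)phosphonate, K2CO3, MeOH, 0 °C) should give the C7 triethylsilyl ether of 16, F5. Selective removal of the triethylsilyl group (PPTS, MeOH/CH2Cl2, 0 °C) should return to the route at 16.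

Step 22 (desilylation at the quinone level). Once the C15 hydroxyl is free next to the quinone, internal redox tautomerisation to a C15 ketone hydroquinone or dehydration towards a quinone methide may consume material. The fallback unveils the hydroxyl only at the hydroquinone oxidation level. Setting out from 28, reduction with Na2S2O4 (EtOAc/H2O, argon) should give the silyl-protected hydroquinone [(4E,6Z,8S,9R,10E,12S,13R,14S,16S,17R)-17-[(tert-butyldimethylsilyl)oxy]-20,22-dihydroxy-13,14-dimethoxy-4,8,10,12,16-pentamethyl-3-oxo-2-azabicyclo[16.3.1]docosa-1(22),4,6,10,18,20-hexaen-9-yl] carbamate F6. Treatment with HF·pyridine (THF, 0 °C, argon) should then give 30 directly.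

**Further compounds**

F1 | step 19 | (2E,4Z,6S,7R,8E,10S,11R,12S,14S,15R)-15-[(tert-butyldimethylsilyl)oxy]-15-[2,5-dimethoxy-3-(4,4,5,5-tetramethyl-1,3,2-dioxaborolan-2-yl)phenyl]-7-hydroxy-11,12-dimethoxy-2,6,8,10,14-pentamethylpentadeca-2,4,8-trienamide | COc1cc(B2OC(C)(C)C(C)(C)O2)c(OC)c(c1)[C@H](O[Si](C)(C)C(C)(C)C)[C@@H](C)C[C@H](OC)[C@H](OC)[C@@H](C)/C=C(\C)[C@H](O)[C@@H](C)\C=C/C=C(\C)C(N)=O
F2 | step 13 | (2R,3R,4E,6S,7R,8S,10S,11R)-1-[(4S)-4-benzyl-2-thioxo-1,3-thiazolidin-3-yl]-11-(3-bromo-2,5-dimethoxyphenyl)-11-[(tert-butyldimethylsilyl)oxy]-3-hydroxy-7,8-dimethoxy-2,4,6,10-tetramethylundec-4-en-1-one | COc1cc(Br)c(OC)c(c1)[C@H](O[Si](C)(C)C(C)(C)C)[C@@H](C)C[C@H](OC)[C@H](OC)[C@@H](C)/C=C(\C)[C@H](O)[C@@H](C)C(=O)N1[C@@H](Cc2ccccc2)CSC1=S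
F3 | step 13 | C7 triethylsilyl ether of F2 | COc1cc(Br)c(OC)c(c1)[C@H](O[Si](C)(C)C(C)(C)C)[C@@H](C)C[C@H](OC)[C@H](OC)[C@@H](C)/C=C(\C)[C@H](O[Si](CC)(CC)CC)[C@@H](C)C(=O)N1[C@@H](Cc2ccccc2)CSC1=S
F4 | step 13 | (2R,3R,4E,6S,7R,8S,10S,11R)-11-(3-bromo-2,5-dimethoxyphenyl)-11-[(tert-butyldimethylsilyl)oxy]-7,8-dimethoxy-2,4,6,10-tetramethyl-3-[(triethylsilyl)oxy]undec-4-enal | COc1cc(Br)c(OC)c(c1)[C@H](O[Si](C)(C)C(C)(C)C)[C@@H](C)C[C@H](OC)[C@H](OC)[C@@H](C)/C=C(\C)[C@H](O[Si](CC)(CC)CC)[C@@H](C)C=O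
F5 | step 13 | C7 triethylsilyl ether of 16 | COc1cc(Br)c(OC)c(c1)[C@H](O[Si](C)(C)C(C)(C)C)[C@@H](C)C[C@H](OC)[C@H](OC)[C@@H](C)/C=C(\C)[C@H](O[Si](CC)(CC)CC)[C@@H](C)C#C
F6 | step 22 | [(4E,6Z,8S,9R,10E,12S,13R,14S,16S,17R)-17-[(tert-butyldimethylsilyl)oxy]-20,22-dihydroxy-13,14-dimethoxy-4,8,10,12,16-pentamethyl-3-oxo-2-azabicyclo[16.3.1]docosa-1(22),4,6,10,18,20-hexaen-9-yl] carbamate | CO[C@H]1[C@@H](OC)C[C@H](C)[C@@H](O[Si](C)(C)C(C)(C)C)c2cc(O)cc(c2O)NC(=O)/C(C)=C/C=C\[C@H](C)[C@@H](OC(N)=O)/C(C)=C/[C@@H]1C
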